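**Retrosynthetic overview**

1. Numbering: ring A is the cycloheptane C1 (C(OH)–acyl), C5 (CH–O-acyl), C6 (CH–O of the lactone), C7, C8 (CH2), C9 (CHOH), C10 (CHMe); ring B is the methylene lactone (C6, C7, C11, C12, O; C13 = CH2); side chain C2(=O)–C3–C4(OH)–C15; α is the face of the lactone oxygen.
2. Late stage: C2=O from a C2≡C3 alkyne (gold hydration steered by the cis C9–OH); C9–OH from a C9 ketone (from a C9 carboxylate by Curtius rearrangement, reduction directed by C1–OH); C5 ester by carboxylate opening of a C1/C5 α-epoxide.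
3. Ring B by iodolactonisation of C5=C6 with the acrylate on C7; C1–C2 by addition of the cerium acetylide of (R)-but-3-yn-2-ol to a C1 ketone.
4. Ring A is formed first: C6–C7 and C9–C10 arise in one operation by (4+3) union of a vinylcarbenoid (C7–C8–C9, from 10) with a 1-methoxy-3-silyloxy diene (C10–C1–C5–C6, 3).
5. Enabling feature: ring A divides into a three-carbon arc C7–C8–C9 (C9 oxidised, C7 carrying C11–C13 of ring B) and a four-carbon arc C10–C1–C5–C6 with oxygen on C1 and C6, i.e. a vinylcarbenoid/dioxygenated diene pair; the C7 substituent and the C10 methyl flanking the three-carbon arc are cis, as a boat Cope transition state delivers.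

Key step: step 7

Remark 1: the catalyst enantiomer in step 7 is chosen by analogy with the accepted model for donor/acceptor carbenoid cyclopropanation by the prolinate catalysts; one calibration run settles the choice.
Remark 2: α/β descriptors refer to the numbering above (α: lactone O, C7–C11 bond, C10 methyl, C1–OH; β: C5–O-acyl, C9–OH, C1–C2 bond).

**Route**

Step 1
Reactants: 1 (E)-4-methoxybut-3-en-2-one
Product: 2 (E)-1-methoxypent-1-en-3-one
Conditions: LiN(iPr)2, THF, −78 °C; MeI, −78 → −20 °C
Reagents that add atoms: iodomethane CI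
Why: Kinetic enolate formation at the methyl group and C-alkylation with MeI should give the ethyl ketone without touching the β-methoxy enone.

Step 2
Reactants: 2 (E)-1-methoxypent-1-en-3-one
Product: 3 (1E,3Z)-3-(tert-butyldimethylsilyloxy)-1-methoxypenta-1,3-diene
Conditions: TBSOTf, Et3N, Et2O, 0 °C
Reagents that add atoms: tert-butyldimethylsilyl trifluoromethanesulfonate CC(C)(C)[Si](C)(C)OS(=O)(=O)C(F)(F)F
Why: Soft enolisation/O-silylation of the ethyl ketone under amine/silyl triflate conditions should give the (Z)-silyl enol ether (methyl cis to OSi), the geometry the key step needs.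

Step 3
Reactants: 4 methyl 4-oxobutanoate; 5 tert-butyl acrylate
Product: 7 tert-butyl 2-(5-oxooxolan-2-yl)prop-2-enoate (racemic), via hydroxy ester 6 (not isolated)
Conditions: DABCO (0.5 equiv), neat, rt, 5 d; then p-TsOH·H2O (5 mol%), PhMe, 50 °C
Reagents that add atoms: none
Why: Morita–Baylis–Hillman addition of the acrylate to the aldehyde gives a γ-hydroxy ester that lactonises with loss of methanol; the stereocentre is racemic and is destroyed in step 4.

Step 4
Reactants: 7 tert-butyl 2-(5-oxooxolan-2-yl)prop-2-enoate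
Product: 8 (3E)-5-(tert-butoxycarbonyl)hexa-3,5-dienoic acid
Conditions: Pd(PPh3)4 (5 mol%), THF, 60 °C
Reagents that add atoms: none
Why: Zerovalent palladium ionises the allylic lactone C–O bond (Tsuji–Trost type π-allyl formation) and β-hydride elimination should open the ring to the (E)-dienoic acid.

Step 5
Reactants: 8 (3E)-5-(tert-butoxycarbonyl)hexa-3,5-dienoic acid
Product: 9 1-tert-butyl 6-(2,2,2-trichloroethyl) (3E)-2-methylidenehex-3-enedioate
Conditions: Cl3CCH2OH, DCC, DMAP (5 mol%), CH2Cl2, 0 °C
Reagents that add atoms: 2,2,2-trichloroethanol OCC(Cl)(Cl)Cl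
Why: Steglich esterification installs an ester that zinc can cleave later beside a lactone and a secondary ester; any double-bond migration into conjugation is harmless because step 6 passes through the common dienolate.

Step 6
Reactants: 9 1-tert-butyl 6-(2,2,2-trichloroethyl) (3E)-2-methylidenehex-3-enedioate
Product: 10 1-tert-butyl 6-(2,2,2-trichloroethyl) (3E)-5-diazo-2-methylidenehex-3-enedioate
Conditions: 4-acetamidobenzenesulfonyl azide, DBU, MeCN, 0 °C; used at once
Reagents that add atoms: 4-acetamidobenzenesulfonyl azide CC(=O)Nc1ccc(cc1)S(=O)(=O)N=[N+]=[N-]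
Why: Regitz diazo transfer to the α-carbon of the vinylogous ester dienolate should give the (E)-vinyldiazoacetate, the standard access to this reagent class.

Step 7
Reactants: 3 (1E,3Z)-3-(tert-butyldimethylsilyloxy)-1-methoxypenta-1,3-diene; 10 1-tert-butyl 6-(2,2,2-trichloroethyl) (3E)-5-diazo-2-methylidenehex-3-enedioate
Product: 12 2,2,2-trichloroethyl 7α-[1-(tert-butoxycarbonyl)ethenyl]-1-(tert-butyldimethylsilyloxy)-6α-methoxy-10α-methylcyclohepta-1(5),8-diene-9-carboxylate, via cis-divinylcyclopropane 11 (not isolated)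
Conditions: 3 (3 equiv), Rh2(DOSP)4 (1 mol%, enantiomer that gives 12), hexanes, −40 °C, 10 added over 2 h, then rt
Reagents that add atoms: none
Why: Loss of N2 from 10 on the divalent-rhodium catalyst should give a donor/acceptor vinylcarbenoid whose carbenoid carbon (C9) is attacked by the diene terminus C10 of 3 and closes onto C1 to the cis-divinylcyclopropane 11, which rearranges by a Cope shift that forms C6–C7 and opens the three-membered ring. The closest known reaction type is the rhodium-catalysed tandem cyclopropanation/Cope rearrangement (formal (4+3) cycloaddition) of vinyldiazoacetates with 1-alkoxy- and 2-silyloxy-1,3-dienes. Ring A is closed in two stages, first as a three-membered ring by carbene transfer to C10=C1 (bonds C9–C10 and C9–C1) and then by [3,3]-sigmatropic ring expansion through the boat transition state, the only one open to a cis-divinylcyclopropane. C10 is fixed by stereospecific syn addition to the (Z)-enol ether on the carbenoid face selected by the chiral carboxylate ligands, C7 by the (E)-alkene of 10 in the boat, which puts the C7 substituent cis to the C10 methyl, and the C6 methoxy centre (cis to C7 from the (E)-enol ether) is removed in step 8. The step needs attack at C10 rather than at C5 or at the vinylogous carbon C7, and seven- rather than five-membered closure: both oxygen donors of 3 (OMe at C6 through the diene, OSi at C1 directly) polarise it towards C10, the vinyl terminus of the carbenoid is substituted, and the hydrocarbon solvent disfavours zwitterionic [3+2] closure. A trans-divinyl isomer of the push–pull cyclopropane can reopen and reclose, so that material is funnelled through the one isomer able to rearrange.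

Step 8
Reactants: 12 cycloheptadiene silyl enol ether
Product: 13 2,2,2-trichloroethyl 7α-[1-(tert-butoxycarbonyl)ethenyl]-10α-methyl-1-oxocyclohepta-5,8-diene-9-carboxylate
Conditions: 1 M HCl (aq), THF, 0 °C, 15 min; used without storage
Reagents that add atoms: none
Why: Hydrolysis of the silyl enol ether and acid-induced β-elimination of methanol (the usual unmasking of 1-methoxy-3-silyloxy-diene adducts) should give the C5=C6 enone, with C7 and C10 untouched under brief cold acid.

Step 9
Reactants: 14 (R)-but-3-yn-2-ol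
Product: 15 (R)-tert-butyl(but-3-yn-2-yloxy)dimethylsilane
Conditions: TBSCl, imidazole, DMF, rt
Reagents that add atoms: tert-butyldimethylsilyl chloride CC(C)(C)[Si](C)(C)Cl
Why: Standard silylation of the secondary alcohol; the stereocentre (future C4) is not involved.

Step 10
Reactants: 13 dienone; 15 (R)-tert-butyl(but-3-yn-2-yloxy)dimethylsilane
Product: 16 2,2,2-trichloroethyl 7α-[1-(tert-butoxycarbonyl)ethenyl]-1α-hydroxy-10α-methyl-1β-[(3R)-3-(tert-butyldimethylsilyloxy)but-1-ynyl]cyclohepta-5,8-diene-9-carboxylate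
Conditions: 15 (1.5 equiv), n-BuLi, THF, −78 °C; CeCl3, −78 °C, 1 h; 13, −78 °C; AcOH, −78 °C
Reagents that add atoms: none
Why: The weakly basic trivalent-cerium acetylide should add 1,2 to the enolisable enone faster than it deprotonates, entering on the β face anti to the C10 methyl (held pseudo-axial by allylic strain with the C9 ester), which sets C1 with the hydroxyl α.

Step 11
Reactants: 16 tertiary propargylic alcohol
Product: 17 iodolactone (ring B cis-fused with O at C6 α; 5β-iodo; 1α-hydroxy; C9 trichloroethyl ester)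
Conditions: I2 (3 equiv), NaHCO3, MeCN, 0 °C, dark
Reagents that add atoms: iodine II
Why: Iodolactonisation: the carbonyl oxygen of the tert-butyl ester on the α face of C7 attacks C6 of the iodonium ion 5-exo and anti to iodine, so the lactone is cis-fused, iodine sits β on C5 and the tert-butyl group leaves as isobutene.

Step 12
Reactants: 17 iodolactone
Product: 18 1α,5α-epoxide
Conditions: Ag2O (1.5 equiv), THF, rt, dark
Reagents that add atoms: none
Why: Silver-assisted intramolecular Williamson closure (3-exo-tet) of the trans-iodohydrin: the α C1–OH displaces the β C5–I with inversion, giving the α-epoxide under non-basic conditions that spare the methylene lactone.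

Step 13
Reactants: 18 1α,5α-epoxide; 19 (S)-2-methylbutanoic acid
Product: 20 5β-[(S)-2-methylbutanoyloxy]-1α-hydroxy lactone (alkyne at C1, trichloroethyl ester at C9)
Conditions: 19 (5 equiv), Cs2CO3 (1.5 equiv), DMF, 60 °C
Reagents that add atoms: none
Why: SN2 opening of the trisubstituted epoxide by the cesium carboxylate at its only secondary carbon (C5, trans-diaxial, inversion) should place the ester β on C5 and leave the α tertiary hydroxyl on C1.

Step 14
Reactants: 20 trichloroethyl ester
Product: 21 C9 carboxylic acid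
Conditions: Zn dust, AcOH/THF (1:3), rt
Reagents that add atoms: none
Why: Reductive β-elimination of the 2,2,2-trichloroethyl group by zinc frees the conjugated acid while the lactone, the secondary ester and the silyl ether are inert.

Step 15
Reactants: 21 C9 carboxylic acid
Product: 24 C9 ketone (C8 now CH2), via acyl azide 22 (not isolated), via vinyl isocyanate 23 (not isolated)
Conditions: (PhO)2P(O)N3, Et3N, PhMe, 0 °C → rt; aqueous wash; PhMe, 80 °C; then THF/H2O/AcOH (8:2:1), 40 °C
Reagents that add atoms: water O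
Why: Curtius rearrangement of the α,β-unsaturated acyl azide gives the vinyl isocyanate, whose hydration, decarboxylation and imine hydrolysis deliver the C9 ketone; the amine base is washed out before heating and the hydrolysis is weakly acidic so that the C10 centre and the β-hydroxy ketone survive.

Step 16
Reactants: 24 C9 ketone
Product: 25 9β-alcohol (1α,9β-diol)
Conditions: Me4NBH(OAc)3 (6 equiv), MeCN/AcOH (1:1), −25 °C
Reagents that add atoms: none
Why: Evans–Saksena hydroxyl-directed reduction: the α C1–OH binds boron and delivers hydride intramolecularly to the α face of C9, so the new hydroxyl is β (1,3-anti); the methylene lactone, esters and alkyne are not reduced.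

Step 17
Reactants: 25 1α,9β-diol alkyne
Product: 27 O-silyl ether of the target (C2 ketone, C4–OTBS), via bicyclic enol ether 26 (not isolated)
Conditions: Ph3PAuNTf2 (5 mol%), THF/H2O (10:1), rt; then p-TsOH·H2O (10 mol%), rt
Reagents that add atoms: water O
Why: Monovalent-gold-catalysed 5-exo-dig hydroalkoxylation by the cis C9–OH (the C5 ester carbonyl can assist in the same sense, 6-exo) puts oxygen on C2, and hydrolysis of the enol ether 26 gives the C2 ketone with C3 as CH2 and returns C9–OH.

Step 18
Reactants: 27 O-silyl ether of the target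
Product: 28 CNP0291806.4 (target)
Conditions: HF·pyridine, pyridine/THF, 0 °C → rt
Reagents that add atoms: none
Why: Buffered fluoride desilylation frees the C4 hydroxyl without eliminating the β-hydroxy ketone or adding to the methylene lactone.

**Compound list**

1 | (E)-4-methoxybut-3-en-2-one | CO/C=C/C(C)=O | starting material
2 | (E)-1-methoxypent-1-en-3-one | CCC(=O)/C=C/OC | intermediate
3 | (1E,3Z)-3-(tert-butyldimethylsilyloxy)-1-methoxypenta-1,3-diene | CO/C=C/C(O[Si](C)(C)C(C)(C)C)=C/C | intermediate
4 | methyl 4-oxobutanoate | COC(=O)CCC=O | starting material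
5 | tert-butyl acrylate | C=CC(=O)OC(C)(C)C | starting material
6 | tert-butyl 3-hydroxy-6-methoxy-2-methylidene-6-oxohexanoate (racemic) | C=C(C(O)CCC(=O)OC)C(=O)OC(C)(C)C | intermediate
7 | tert-butyl 2-(5-oxooxolan-2-yl)prop-2-enoate (racemic) | C=C(C1CCC(=O)O1)C(=O)OC(C)(C)C | intermediate
8 | (3E)-5-(tert-butoxycarbonyl)hexa-3,5-dienoic acid | C=C(/C=C/CC(=O)O)C(=O)OC(C)(C)C | intermediate
9 | 1-tert-butyl 6-(2,2,2-trichloroethyl) (3E)-2-methylidenehex-3-enedioate | C=C(/C=C/CC(=O)OCC(Cl)(Cl)Cl)C(=O)OC(C)(C)C | intermediate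
10 | 1-tert-butyl 6-(2,2,2-trichloroethyl) (3E)-5-diazo-2-methylidenehex-3-enedioate | C=C(/C=C/C(=[N+]=[N-])C(=O)OCC(Cl)(Cl)Cl)C(=O)OC(C)(C)C | intermediate
11 | cis-divinylcyclopropane: 2,2,2-trichloroethyl 1-[(E)-3-(tert-butoxycarbonyl)buta-1,3-dienyl]-2-(tert-butyldimethylsilyloxy)-2-[(E)-2-methoxyethenyl]-3-methylcyclopropanecarboxylate, the two alkenyl groups cis, methyl cis to OTBS | C=C(C(=O)OC(C)(C)C)/C=C/[C@@]1(C(=O)OCC(Cl)(Cl)Cl)[C@H](C)[C@@]1(O[Si](C)(C)C(C)(C)C)/C=C/OC | intermediate
12 | 2,2,2-trichloroethyl 7α-[1-(tert-butoxycarbonyl)ethenyl]-1-(tert-butyldimethylsilyloxy)-6α-methoxy-10α-methylcyclohepta-1(5),8-diene-9-carboxylate | C=C(C(=O)OC(C)(C)C)[C@@H]1C=C(C(=O)OCC(Cl)(Cl)Cl)[C@H](C)C(O[Si](C)(C)C(C)(C)C)=C[C@@H]1OC | intermediate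
13 | 2,2,2-trichloroethyl 7α-[1-(tert-butoxycarbonyl)ethenyl]-10α-methyl-1-oxocyclohepta-5,8-diene-9-carboxylate | C=C(C(=O)OC(C)(C)C)[C@@H]1C=C(C(=O)OCC(Cl)(Cl)Cl)[C@H](C)C(=O)C=C1 | intermediate
14 | (R)-but-3-yn-2-ol | C#C[C@@H](C)O | starting material
15 | (R)-tert-butyl(but-3-yn-2-yloxy)dimethylsilane | C#C[C@@H](C)O[Si](C)(C)C(C)(C)C | intermediate
16 | tertiary propargylic alcohol: 13 with 1α-OH and 1β-[(3R)-3-(tert-butyldimethylsilyloxy)but-1-ynyl] | C=C(C(=O)OC(C)(C)C)[C@@H]1C=C(C(=O)OCC(Cl)(Cl)Cl)[C@H](C)[C@@](O)(C#C[C@@H](C)O[Si](C)(C)C(C)(C)C)C=C1 | intermediate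
17 | iodolactone: cis-fused α-methylene-γ-lactone (O at C6 α), 5β-iodo, 1α-hydroxy, 1β-alkynyl, 10α-methyl, C8=C9 with trichloroethyl ester | C=C1C(=O)O[C@@H]2[C@H]1C=C(C(=O)OCC(Cl)(Cl)Cl)[C@H](C)[C@@](O)(C#C[C@@H](C)O[Si](C)(C)C(C)(C)C)[C@H]2I | intermediate
18 | 1α,5α-epoxide of the lactone | C=C1C(=O)O[C@@H]2[C@H]1C=C(C(=O)OCC(Cl)(Cl)Cl)[C@H](C)[C@]3(C#C[C@@H](C)O[Si](C)(C)C(C)(C)C)O[C@H]23 | intermediate
19 | (S)-2-methylbutanoic acid | CC[C@H](C)C(=O)O | starting material
20 | 5β-[(S)-2-methylbutanoyloxy]-1α-hydroxy lactone, trichloroethyl ester at C9 | C=C1C(=O)O[C@@H]2[C@H]1C=C(C(=O)OCC(Cl)(Cl)Cl)[C@H](C)[C@@](O)(C#C[C@@H](C)O[Si](C)(C)C(C)(C)C)[C@H]2OC(=O)[C@@H](C)CC | intermediate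
21 | C9 carboxylic acid of 20 | C=C1C(=O)O[C@@H]2[C@H]1C=C(C(=O)O)[C@H](C)[C@@](O)(C#C[C@@H](C)O[Si](C)(C)C(C)(C)C)[C@H]2OC(=O)[C@@H](C)CC | intermediate
22 | C9 acyl azide | C=C1C(=O)O[C@@H]2[C@H]1C=C(C(=O)N=[N+]=[N-])[C@H](C)[C@@](O)(C#C[C@@H](C)O[Si](C)(C)C(C)(C)C)[C@H]2OC(=O)[C@@H](C)CC | intermediate
23 | C9 vinyl isocyanate | C=C1C(=O)O[C@@H]2[C@H]1C=C(N=C=O)[C@H](C)[C@@](O)(C#C[C@@H](C)O[Si](C)(C)C(C)(C)C)[C@H]2OC(=O)[C@@H](C)CC | intermediate
24 | C9 ketone (C8 = CH2) | C=C1C(=O)O[C@@H]2[C@H]1CC(=O)[C@H](C)[C@@](O)(C#C[C@@H](C)O[Si](C)(C)C(C)(C)C)[C@H]2OC(=O)[C@@H](C)CC | intermediate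
25 | 1α,9β-diol with C1 alkyne | C=C1C(=O)O[C@@H]2[C@H]1C[C@@H](O)[C@H](C)[C@@](O)(C#C[C@@H](C)O[Si](C)(C)C(C)(C)C)[C@H]2OC(=O)[C@@H](C)CC | intermediate
26 | bicyclic (Z)-enol ether bridging C9–O and C2 | C=C1C(=O)O[C@@H]2[C@H]1C[C@H]3O/C(=C\[C@@H](C)O[Si](C)(C)C(C)(C)C)[C@](O)([C@H]3C)[C@H]2OC(=O)[C@@H](C)CC | intermediate
27 | C4-O-tert-butyldimethylsilyl ether of the target | C=C1C(=O)O[C@@H]2[C@H]1C[C@@H](O)[C@H](C)[C@@](O)(C(=O)C[C@@H](C)O[Si](C)(C)C(C)(C)C)[C@H]2OC(=O)[C@@H](C)CC | intermediate
28 | CNP0291806.4, (1S,5S,6R,7S,9R,10S) in the numbering above, side chain (R)-3-hydroxybutanoyl, ester (S)-2-methylbutanoate | C=C1C(=O)O[C@@H]2[C@H]1C[C@@H](O)[C@H](C)[C@@](O)(C(=O)C[C@@H](C)O)[C@H]2OC(=O)[C@@H](C)CC | target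

**Summary**

Total step count: 18. Longest linear sequence: 15 steps (steps 3–8 and 10–18).

Steps most likely to fail:

Step 7. The carbenoid must be transferred to a methyl-bearing, trisubstituted enol-ether terminus, and with the bulky trichloroethyl ester the face selectivity at the carbenoid may be low, so that the cycloadduct forms with insufficient enantiomeric purity. Fallback (stereocontrol moved from the catalyst to the chiral-pool side chain): 3 and 10 are united with the achiral carboxylate complex Rh2(esp)2 (esp = α,α,α′,α′-tetramethyl-1,3-benzenedipropionate) under otherwise forcing conditions, giving 12 together with its enantiomer F1. Acid unmasking as in step 8 gives 13 and its enantiomer F2. Addition of the enantiopure cerium acetylide from 15 as in step 10 then gives 16 and the ring-enantiomeric diastereomer F3, which differ as diastereomers because C4 is fixed as R and are separated by chromatography. The fallback sets out from 3 and 10 and returns at 16.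

Step 10. The acetylide may deprotonate C10 (α to the ketone and allylic to the C8=C9 enoate), after which migration of the C8=C9 bond into conjugation would erase the C10 centre before 1,2-addition occurs. Fallback (the enone is consumed first, the alkyne is added to a more electrophilic, non-conjugated ketone): from 13, hydroperoxide epoxidation of the enone C5=C6 (H2O2, catalytic K2CO3, MeOH, −20 °C; too weakly basic to enolise C10), anti to the C7 substituent, gives the 5β,6β-epoxy ketone F4. Camphorsulfonic acid in CH2Cl2 lets the tert-butyl ester open the epoxide at C6 with inversion (isobutene lost), giving the cis-fused hydroxy keto lactone F5 with the C5 hydroxyl β. The cerium acetylide from 15 (2.5 equiv) adds to the chelated α-hydroxy ketone anti to the C10 methyl to give the diol F6. Steglich monoacylation of the secondary C5 hydroxyl with 19 (DCC, DMAP) returns to the route at 20.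

Step 13. Substitution at C5, a ring carbon next to the fully substituted C1, may be too slow, so that opening at the propargylic C1 or addition to the methylene lactone takes over. Fallback (the C5 oxygen is brought in as an epoxide oxygen instead of by substitution): from 16, the tertiary hydroxyl is silylated (TMSOTf, 2,6-lutidine) to the trimethylsilyl ether F7. m-CPBA epoxidises C5=C6 from the β face, anti to the silyloxy group and the C7 substituent, giving the epoxide F8. Camphorsulfonic acid triggers 5-exo opening at C6 by the tert-butyl ester with inversion, with loss of isobutene and of the trimethylsilyl group, to give the diol F6 of the preceding fallback. Steglich acylation of its secondary C5 hydroxyl with 19 returns to the route at 20.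

Further compounds
F1 | step 7 | enantiomer of 12 | C=C(C(=O)OC(C)(C)C)[C@H]1C=C(C(=O)OCC(Cl)(Cl)Cl)[C@@H](C)C(O[Si](C)(C)C(C)(C)C)=C[C@H]1OC
F2 | step 7 | enantiomer of 13 | C=C(C(=O)OC(C)(C)C)[C@H]1C=C(C(=O)OCC(Cl)(Cl)Cl)[C@@H](C)C(=O)C=C1
F3 | step 7 | diastereomer of 16 with C1, C7 and C10 inverted and C4 still R | C=C(C(=O)OC(C)(C)C)[C@H]1C=C(C(=O)OCC(Cl)(Cl)Cl)[C@@H](C)[C@](O)(C#C[C@@H](C)O[Si](C)(C)C(C)(C)C)C=C1
F4 | step 10 | 5β,6β-epoxy ketone from 13 | C=C(C(=O)OC(C)(C)C)[C@@H]1C=C(C(=O)OCC(Cl)(Cl)Cl)[C@H](C)C(=O)[C@H]2O[C@@H]12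
F5 | step 10 | cis-fused methylene lactone with 5β-hydroxy and C1 ketone | C=C1C(=O)O[C@@H]2[C@H]1C=C(C(=O)OCC(Cl)(Cl)Cl)[C@H](C)C(=O)[C@H]2O
F6 | step 10 | 1α,5β-diol lactone with C1 alkyne (20 without the 2-methylbutanoyl group) | C=C1C(=O)O[C@@H]2[C@H]1C=C(C(=O)OCC(Cl)(Cl)Cl)[C@H](C)[C@@](O)(C#C[C@@H](C)O[Si](C)(C)C(C)(C)C)[C@H]2O
F7 | step 13 | C1-O-trimethylsilyl ether of 16 | C=C(C(=O)OC(C)(C)C)[C@@H]1C=C(C(=O)OCC(Cl)(Cl)Cl)[C@H](C)[C@@](O[Si](C)(C)C)(C#C[C@@H](C)O[Si](C)(C)C(C)(C)C)C=C1
F8 | step 13 | 5β,6β-epoxide of F7 | C=C(C(=O)OC(C)(C)C)[C@@H]1C=C(C(=O)OCC(Cl)(Cl)Cl)[C@H](C)[C@@](O[Si](C)(C)C)(C#C[C@@H](C)O[Si](C)(C)C(C)(C)C)[C@H]2O[C@@H]12
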